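## Retrosynthetic overview

1. Numbering (benzofuran): ring A is the dihydrofuran O1–C2–C3–C3a–C7a; ring B is the carbocycle C3a–C4(=O)–C5(Me2)–C6(=O)–C7(enolised isobutyryl)–C7a.
2. Ring B is cut at C4–C5 and C7–C7a in an anionic [3+3] annulation. C5–C6–C7 plus the isobutyryl group is the dianion of commercial 2,6-dimethylheptane-3,5-dione. C4–C3a–C7a is the α-[bis(methylsulfanyl)methylidene] γ-lactone 9, in which O1 is still acylated by C4.
3. Enabling feature: C4 and C7a, the two ring B carbons flanking C3a, are both at the carboxylic acid oxidation level, and O1 lies γ to C4 (through C3a–C3–C2). Ring A can therefore be stored as a γ-lactone on C4 and handed over to C7a when the lactone is opened. The C5–C6–C7–acyl segment is a hidden C2-symmetric diketone, so either isopropyl terminus gives the same product.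
4. Both stereocentres come from one Sharpless asymmetric epoxidation of geraniol. C2 is fixed by an invertive 5-exo lactonisation of a γ,δ-epoxy acid; the tertiary carbinol keeps the epoxide configuration.
5. Ring order: γ-lactone (step 4), then ring B and ring A in one operation (step 7), in which the lactone ring is consumed. A methoxymethyl ether on the tertiary alcohol is the only protecting group.

Key step: step 7

Remark: the target is an enolised β-triketone; the drawn enol (7Z, hydroxyl hydrogen-bonded to the C6 carbonyl) is taken as the representation of the rapidly equilibrating tautomers that the route delivers.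

## Route

Step 1
Reactants: 1 geraniol
Product: 2 (2R,3R)-2,3-epoxygeraniol
Conditions: Ti(OiPr)4 (5 mol%), D-(−)-diethyl tartrate (7 mol%), t-BuOOH (anhydrous, 2 equiv), 4 Å molecular sieves, CH2Cl2, −20 °C
Reagents that add atoms: tert-butyl hydroperoxide, CC(C)(C)OO
Why: Sharpless asymmetric epoxidation; the titanium tartrate catalyst binds the allylic hydroxyl, so only the 2,3-alkene reacts, and D-(−)-diethyl tartrate should deliver oxygen to the face that gives the (2R,3R)-epoxide, which sets both stereocentres of the target.

Step 2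
Reactants: 2 (2R,3R)-2,3-epoxygeraniol
Product: 3 (2S,3R)-2-(iodomethyl)-3-methyl-3-(4-methylpent-3-en-1-yl)oxirane (epoxy iodide)
Conditions: PPh3, I2, imidazole, CH2Cl2, 0 °C → rt
Reagents that add atoms: iodine, II
Why: Appel-type iodination replaces the primary hydroxyl by iodide at C1 without touching the buffered epoxide; the descriptor at the oxirane CH changes to S only because iodine changes the priorities.

Step 3
Reactants: 3 epoxy iodide
Product: 4 methyl 3-[(2R,3R)-3-methyl-3-(4-methylpent-3-en-1-yl)oxiran-2-yl]propanoate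
Conditions: methyl acetate, LiN(iPr)2 (commercial solution), THF, −78 °C; then 3, DMPU, −78 → −40 °C
Reagents that add atoms: methyl acetate, CC(=O)OC
Why: Alkylation of a lithium ester enolate by SN2 at the primary iodomethyl carbon, which should be faster than attack at the hindered trisubstituted epoxide, adds the two carbons that become C3a and C4; no stereocentre is affected.

Step 4
Reactants: 4 methyl epoxy ester
Product: 6 (5S)-5-[(2R)-2-hydroxy-6-methylhept-5-en-2-yl]oxolan-2-one (hydroxy lactone), via epoxy acid 5 (not isolated)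
Conditions: LiOH, THF/MeOH/H2O, 0 °C → rt; then 1 M HCl to pH 4; then PPTS (cat.), CH2Cl2, rt
Reagents that add atoms: lithium hydroxide, [Li+].[OH-]
Why: Saponification followed by intramolecular epoxide opening by the carboxyl oxygen (5-exo-tet, SN2 at the secondary oxirane carbon, preferred over 6-endo attack at the tertiary carbon under weakly acidic conditions) should give the γ-lactone; inversion sets (S) at the future C2 and the tertiary C–O bond keeps (R).

Step 5
Reactants: 6 hydroxy lactone
Product: 7 (5S)-5-[(2R)-2-(methoxymethoxy)-6-methylhept-5-en-2-yl]oxolan-2-one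
Conditions: MeOCH2Cl, iPr2NEt, n-Bu4NI (cat.), ClCH2CH2Cl, 0 → 50 °C
Reagents that add atoms: chloromethyl methyl ether, COCCl
Why: Methoxymethyl ether formation caps the tertiary hydroxyl so that it cannot form a xanthate in step 6 or compete for C7a in step 7; an acetal is chosen because it cannot migrate to a neighbouring alkoxide as a silyl group could.

Step 6
Reactants: 7 methoxymethyl-protected lactone
Product: 9 (5S)-3-[bis(methylsulfanyl)methylidene]-5-[(2R)-2-(methoxymethoxy)-6-methylhept-5-en-2-yl]oxolan-2-one, via dilithium ene-dithiolate 8 (not isolated)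
Conditions: LiN(SiMe3)2 (2.2 equiv), THF, −78 °C; CS2 (1.2 equiv), −78 → 0 °C; MeI (2.5 equiv), 0 °C → rt
Reagents that add atoms: carbon disulfide, S=C=S; iodomethane, CI
Why: Standard α-oxo ketene dithioacetal synthesis (enolate addition to CS2, second deprotonation to 8, double S-methylation) raises the future C7a to the carboxyl oxidation level with two leaving groups; the stereocentres are remote from the enolate and unaffected.

Step 7
Reactants: 9 lactone ketene dithioacetal; 10 2,6-dimethylheptane-3,5-dione
Product: 14 (2S,7Z)-7-(1-hydroxy-2-methylpropylidene)-2-[(2R)-2-(methoxymethoxy)-6-methylhept-5-en-2-yl]-5,5-dimethyl-2,3-dihydro-1-benzofuran-4,6(5H,7H)-dione (methoxymethyl ether of the target), via diketone dianion 11 (not isolated), via ring-opened alkoxide enolate 12 (not isolated), via thioenone alkoxide 13 (not isolated)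
Conditions: 10 (1.3 equiv), LiN(iPr)2 (commercial solution, 2.6 equiv), THF, −78 → 0 °C; then 9, −78 °C → rt, then 45 °C; then AcOH (excess), 40 °C
Reagents that add atoms: none
Why: Proposed new method: the tertiary terminal carbanion (C5) of dianion 11 should add to the lactone carbonyl of 9 and expel the ring oxygen (Claisen-type acylation, C4–C5 bond) to give 12, whose internal diketonate carbon C7 then displaces one methylsulfanyl group at C7a by conjugate addition–elimination (C7–C7a bond, ring B closed 6-endo-trig) to give 13; on acidification the C2 hydroxyl displaces the second methylsulfanyl group at C7a (ring A closed, formally 5-endo-trig on the push–pull alkene, in effect 5-exo-trig on the sulfur-stabilised cation at C7a), so the oxygen that C4 acylated in the lactone ends up on C7a. The closest known reaction types are the γ-acylation of 1,3-diketone dianions by esters and lactones and the anionic [3+3] annulation of α-oxo ketene dithioacetals with 1,3-dinucleophiles; their combination on a lactone-derived dithioacetal, with transfer of the lactone oxygen, has no direct precedent. No stereocentre is created (C5 carries two methyl groups), and C2 keeps its configuration because only the acyl C4–O1 bond, never the C2–O1 bond, is broken. The step needs the pairing C5→C4 and C7→C7a and not the reverse: the hard, hindered carbanion should prefer the carbonyl to the fully substituted, doubly sulfur-donated C7a, C7a becomes a strong acceptor only once C4 is a ketone, and by then the only nucleophiles within reach are C7 (six-membered ring) and O1 (five-membered ring). The methoxymethyl ether keeps the tertiary oxygen out of the competition for C7a, only C7a carries leaving groups so O1 cannot end up on C4, and the acidic enolised triketone of 14 (formed as its lithium enolate) is the thermodynamic sink that should draw reversible side equilibria (O-attack of the diketonate, hemiketals) to the product.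

Step 8
Reactants: 14 methoxymethyl ether of the target
Product: 15 (2S,7Z)-7-(1-hydroxy-2-methylpropylidene)-2-[(2R)-2-hydroxy-6-methylhept-5-en-2-yl]-5,5-dimethyl-2,3-dihydro-1-benzofuran-4,6(5H,7H)-dione (target)
Conditions: ZnBr2 (3 equiv), n-PrSH (3 equiv), CH2Cl2, 0 °C → rt
Reagents that add atoms: none
Why: Lewis acid/thiol cleavage of the methoxymethyl acetal (ZnBr2 activates the acetal, the thiol traps the methoxymethyl cation) should free the tertiary alcohol under conditions that spare the alkene and the vinylogous ester; no stereocentre is touched.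

## Compound list

1 | geraniol, (2E)-3,7-dimethylocta-2,6-dien-1-ol | CC(C)=CCC/C(C)=C/CO | starting material
2 | (2R,3R)-2,3-epoxygeraniol, [(2R,3R)-3-methyl-3-(4-methylpent-3-en-1-yl)oxiran-2-yl]methanol | CC(C)=CCC[C@@]1(C)O[C@@H]1CO | intermediate
3 | (2S,3R)-2-(iodomethyl)-3-methyl-3-(4-methylpent-3-en-1-yl)oxirane | CC(C)=CCC[C@@]1(C)O[C@@H]1CI | intermediate
4 | methyl 3-[(2R,3R)-3-methyl-3-(4-methylpent-3-en-1-yl)oxiran-2-yl]propanoate | CC(C)=CCC[C@@]1(C)O[C@@H]1CCC(=O)OC | intermediate
5 | 3-[(2R,3R)-3-methyl-3-(4-methylpent-3-en-1-yl)oxiran-2-yl]propanoic acid (formed as its lithium salt, not isolated) | CC(C)=CCC[C@@]1(C)O[C@@H]1CCC(=O)O | intermediate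
6 | (5S)-5-[(2R)-2-hydroxy-6-methylhept-5-en-2-yl]oxolan-2-one | CC(C)=CCC[C@@](C)(O)[C@@H]1CCC(=O)O1 | intermediate
7 | (5S)-5-[(2R)-2-(methoxymethoxy)-6-methylhept-5-en-2-yl]oxolan-2-one | CC(C)=CCC[C@@](C)(OCOC)[C@@H]1CCC(=O)O1 | intermediate
8 | dilithium {(5S)-5-[(2R)-2-(methoxymethoxy)-6-methylhept-5-en-2-yl]-2-oxooxolan-3-ylidene}methanedithiolate (not isolated) | [Li+].[Li+].CC(C)=CCC[C@@](C)(OCOC)[C@@H]1CC(=C([S-])[S-])C(=O)O1 | intermediate
9 | (5S)-3-[bis(methylsulfanyl)methylidene]-5-[(2R)-2-(methoxymethoxy)-6-methylhept-5-en-2-yl]oxolan-2-one | CC(C)=CCC[C@@](C)(OCOC)[C@@H]1CC(=C(SC)SC)C(=O)O1 | intermediate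
10 | 2,6-dimethylheptane-3,5-dione | CC(C)C(=O)CC(=O)C(C)C | starting material
11 | dilithium 2,6-dimethylhepta-2,4-diene-3,5-diolate (not isolated) | [Li+].[Li+].CC(C)C([O-])=CC([O-])=C(C)C | intermediate
12 | dilithium alkoxide enolate of (10S,11R)-8-[bis(methylsulfanyl)methylidene]-10-hydroxy-11-(methoxymethoxy)-2,6,6,11,15-pentamethylhexadec-14-ene-3,5,7-trione (not isolated) | [Li+].[Li+].CC(C)=CCC[C@@](C)(OCOC)[C@@H]([O-])CC(=C(SC)SC)C(=O)C(C)(C)C(=O)C=C([O-])C(C)C | intermediate
13 | dilithium alkoxide enolate of 2-[(2S,3R)-2-hydroxy-3-(methoxymethoxy)-3,7-dimethyloct-6-en-1-yl]-4-(1-hydroxy-2-methylpropylidene)-6,6-dimethyl-3-(methylsulfanyl)cyclohex-2-ene-1,5-dione (not isolated) | [Li+].[Li+].CC(C)=CCC[C@@](C)(OCOC)[C@@H]([O-])CC1=C(SC)C(=C([O-])C(C)C)C(=O)C(C)(C)C1=O | intermediate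
14 | (2S,7Z)-7-(1-hydroxy-2-methylpropylidene)-2-[(2R)-2-(methoxymethoxy)-6-methylhept-5-en-2-yl]-5,5-dimethyl-2,3-dihydro-1-benzofuran-4,6(5H,7H)-dione | CC(C)=CCC[C@@](C)(OCOC)[C@@H]1CC2=C(O1)/C(=C(/O)C(C)C)C(=O)C(C)(C)C2=O | intermediate
15 | (2S,7Z)-7-(1-hydroxy-2-methylpropylidene)-2-[(2R)-2-hydroxy-6-methylhept-5-en-2-yl]-5,5-dimethyl-2,3-dihydro-1-benzofuran-4,6(5H,7H)-dione | CC(C)=CCC[C@@](C)(O)[C@@H]1CC2=C(O1)/C(=C(/O)C(C)C)C(=O)C(C)(C)C2=O | target

## Step count and risks

Total step count: 8. Longest linear sequence: 8 steps (1 → 15); diketone 10 is purchased and enters in step 7.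

**Step 7 (proposed new method).** Three things may go wrong: mis-pairing of the two carbon–carbon bonds (the terminal carbanion adding to the dithioacetal carbon instead of the lactone carbonyl), deprotonation at C3 of 9 followed by β-elimination of the lactone carboxylate, or arrest after the first acylation. The fallback uses known reaction types in the biomimetic order; it sets out from iodide 3 and returns at target 15. Commercial 2-methyl-1-(2,4,6-trihydroxyphenyl)propan-1-one F1 is C-methylated twice at one ring carbon (NaOMe, MeI, MeOH, 0 °C → rt) to the dearomatised 3,5-dihydroxy-6,6-dimethyl-2-(2-methylpropanoyl)cyclohexa-2,4-dien-1-one F2. Its sodium enolate is C-alkylated at the free ring carbon with 3 (NaOMe, MeOH, rt) to 3,5-dihydroxy-6,6-dimethyl-4-{[(2R,3R)-3-methyl-3-(4-methylpent-3-en-1-yl)oxiran-2-yl]methyl}-2-(2-methylpropanoyl)cyclohexa-2,4-dien-1-one F3. On warming, the enol oxygen between the acyl-bearing carbon and the alkylated carbon should open the epoxide 5-exo with inversion and give 15 directly. Closure through the other enol oxygen gives a regioisomer that must be removed by chromatography, which is why this is the fallback and not the route.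

**Step 3.** The SN2 at the oxiranylmethyl iodide may be sluggish, the acetate enolate may self-condense on warming, or proton transfer to the product may be followed by 3-exo opening of the epoxide. The fallback is a malonic ester synthesis; it sets out from 3 and returns at 6, replacing steps 3 and 4. Iodide 3 is alkylated with sodium dimethyl malonate (dimethyl malonate in excess, NaH, THF/DMF, 0 °C → rt) to dimethyl 2-{[(2R,3R)-3-methyl-3-(4-methylpent-3-en-1-yl)oxiran-2-yl]methyl}propanedioate F4. Saponification (LiOH, THF/H2O) and acidification to pH 3 convert F4, by 5-exo closure of a carboxyl group onto the epoxide, into (5S)-5-[(2R)-2-hydroxy-6-methylhept-5-en-2-yl]-2-oxooxolane-3-carboxylic acid F5. Heating F5 in toluene (100 °C) removes CO2 and should give lactone 6.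

**Step 8.** The Lewis acid may ionise the tertiary carbinol or promote its addition to the remote alkene, zinc chelation by the triketone may stall the acetal cleavage, or the thiol may add to the vinylogous ester. The fallback uses a protecting group that leaves in the work-up of the annulation; it sets out from 6 and returns at 15. Lactone 6 is converted with 2-methoxypropene and PPTS (CH2Cl2, 0 °C) into the mixed ketal (5S)-5-{(2R)-2-[(2-methoxypropan-2-yl)oxy]-6-methylhept-5-en-2-yl}oxolan-2-one F6. The conditions of step 6 (LiN(SiMe3)2, CS2, MeI) then give (5S)-3-[bis(methylsulfanyl)methylidene]-5-{(2R)-2-[(2-methoxypropan-2-yl)oxy]-6-methylhept-5-en-2-yl}oxolan-2-one F7. Annulation with 10 as in step 7, warmed until the oxygen closure is complete, should give the ketal-protected product (2S,7Z)-7-(1-hydroxy-2-methylpropylidene)-2-{(2R)-2-[(2-methoxypropan-2-yl)oxy]-6-methylhept-5-en-2-yl}-5,5-dimethyl-2,3-dihydro-1-benzofuran-4,6(5H,7H)-dione F8. An aqueous acetic acid quench (AcOH/THF/H2O, rt) hydrolyses the ketal in the same flask to 15, so no separate deprotection is needed.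

Further compounds
F1 | step 7 | 2-methyl-1-(2,4,6-trihydroxyphenyl)propan-1-one | CC(C)C(=O)c1c(O)cc(O)cc1O
F2 | step 7 | 3,5-dihydroxy-6,6-dimethyl-2-(2-methylpropanoyl)cyclohexa-2,4-dien-1-one | CC(C)C(=O)C1=C(O)C=C(O)C(C)(C)C1=O
F3 | step 7 | 3,5-dihydroxy-6,6-dimethyl-4-{[(2R,3R)-3-methyl-3-(4-methylpent-3-en-1-yl)oxiran-2-yl]methyl}-2-(2-methylpropanoyl)cyclohexa-2,4-dien-1-one | CC(C)=CCC[C@@]1(C)O[C@@H]1CC2=C(O)C(C)(C)C(=O)C(C(=O)C(C)C)=C2O
F4 | step 3 | dimethyl 2-{[(2R,3R)-3-methyl-3-(4-methylpent-3-en-1-yl)oxiran-2-yl]methyl}propanedioate | CC(C)=CCC[C@@]1(C)O[C@@H]1CC(C(=O)OC)C(=O)OC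
F5 | step 3 | (5S)-5-[(2R)-2-hydroxy-6-methylhept-5-en-2-yl]-2-oxooxolane-3-carboxylic acid | CC(C)=CCC[C@@](C)(O)[C@@H]1CC(C(=O)O)C(=O)O1
F6 | step 8 | (5S)-5-{(2R)-2-[(2-methoxypropan-2-yl)oxy]-6-methylhept-5-en-2-yl}oxolan-2-one | CC(C)=CCC[C@@](C)(OC(C)(C)OC)[C@@H]1CCC(=O)O1
F7 | step 8 | (5S)-3-[bis(methylsulfanyl)methylidene]-5-{(2R)-2-[(2-methoxypropan-2-yl)oxy]-6-methylhept-5-en-2-yl}oxolan-2-one | CC(C)=CCC[C@@](C)(OC(C)(C)OC)[C@@H]1CC(=C(SC)SC)C(=O)O1
F8 | step 8 | (2S,7Z)-7-(1-hydroxy-2-methylpropylidene)-2-{(2R)-2-[(2-methoxypropan-2-yl)oxy]-6-methylhept-5-en-2-yl}-5,5-dimethyl-2,3-dihydro-1-benzofuran-4,6(5H,7H)-dione | CC(C)=CCC[C@@](C)(OC(C)(C)OC)[C@@H]1CC2=C(O1)/C(=C(/O)C(C)C)C(=O)C(C)(C)C2=O
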